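The numbers in the tables were computed for substances that don't exist; scatter was added.

The delta run shared this flask's starting charge of 0.34 M but had half its reagent, and its ratio of target to side product stood higher at 1.00 min, at 11.0, than in the pooled readings from 6.00 min on, at 7.00, though that first side reading of 2% carried a scatter of 1.5 percentage points.

| flask | starting material | reagent | remark | time |
|---|---|---|---|---|
| alpha | 0.17 M | 1.2 equiv | run made earlier |  |
| gamma | 0.26 M | 1.2 equiv | run made earlier |  |
| delta | 0.34 M | 0.60 equiv | run made earlier |  |
| flask | 0.34 M | 1.20 equiv |  | 20 min |

- alpha (time / min: target / %, side product / %): 2.50: 41, 9; 5.00: 50, 7; 8.00: 57, 9; 10.0: 60, 12; 12.0: 61, 9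
- gamma (time / min: target / %, side product / %): 2.50: 47, 10; 5.00: 55, 14; 8.00: 63, 14; 10.0: 64, 13; 12.0: 62, 14
- delta (time / min: target / %, side product / %): 1.00: 22, 2; 3.00: 34, 4; 6.00: 40, 5; 8.00: 42, 7; 12.0: 44, 6

(readings scatter by 1.5 percentage points)

- ratio of target to side product at 4.0 s
- ratio of target to side product at 1.0 min
- ratio of target to side product at 20 min

For whoever took over the bench, I multiplied delta's two ratios by its 0.60 equiv, which gave 4.20 late and 6.60 early. This weighted selectivity, the ratio of target to side product times the equivalents of reagent charged, was what I carried, taking it at a given time as independent of the reagent charge at this charge of starting material, assuming the side path uses one reagent more than the target path. Dividing by the flask's 1.20 equiv, I expected a ratio of 5.50 at 1.0 min and, from the late value, 3.50 at 20 min; for 4.0 s I committed only to a ratio above the 1.0 min figure. My note said not to top up the reagent, since this rule lowered the ratio as the equivalents rose.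

The forecast gave 2.2, 2.7 and 3.2, on this ground: “The ratio of target to side product falls as reagent concentration rises”.

The flask gave 29.2, 6.08 and 4.66.

    reagent + intermediate C ⇌ intermediate D (K = 1.32 /M, k = 3.85 /M/s)
    starting material ⇌ intermediate C (K = 0.450, k = 0.00666 /s)
    reagent + intermediate A → target (k = 0.137 /M/s)
    intermediate A ⇌ intermediate B (K = 0.810, k = 0.00593 /s)
    reagent + intermediate D → side product (k = 0.205 /M/s)
    starting material ⇌ intermediate A (K = 0.398, k = 0.156 /s)
    target ⇌ isomer of the product (K = 0.142, k = 0.0831 /s)

Its weighted selectivity came to 7.30 at 1.0 min and 5.59 at 20 min, the latter above my 4.20. Divided by 0.480 equiv, that 5.59 gave 11.6 for a neighbour of this flask differing in that reagent charge, which showed 11.5. In this flask, the step between target and isomer of the product, both ways together, had a relaxation half-life of 1.04 s, far shorter than the 20 min of the run. At 20.0 min the flask held 69.6% of target beside 9.88% of the isomer of the product.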